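**Assumption:** drimane numbering is used for the bicyclic compounds (C4 carries the gem-dimethyl group, C10 the angular methyl, C11 sits on C9, C12 on C8; β is the face of the C10 methyl). The SMILES strings define the absolute configuration.

## Retrosynthetic overview

1. Target 25 ⇒ dialdehyde 24 (phenol silyl ether) ⇒ bis(silyl ether) 23. The two aldehydes are unveiled last, and the C1–O ester bond is cut to diol 18 plus acid 21 (from p-coumaric acid 19).
2. 18 ⇒ tetraol 17 ⇒ lactone 16. Key disconnection: the C5–O bond, together with the C7=C8/C9–H array, from skipped-diene lactone 12 by an O2 ene C–O bond formation and 1,6-hydride transposition.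
3. 12 ⇒ Diels–Alder reaction of (R)-dienol 7 (as its silyl ether) with diester 8, then O1→C11 lactonisation.
4. 7 ⇒ CBS reduction of dienone 6 ⇒ Stork–Danheiser sequence from 2-methylcyclohexane-1,3-dione 1.
5. Ring order: ring A (from 1) → ring B (Diels–Alder, step 5) → temporary γ-lactone (closed in step 5, opened in step 7).

## Route

Step 1
Reactants: 1 2-methylcyclohexane-1,3-dione
Product: 2 3-isobutoxy-2-methylcyclohex-2-en-1-one
Conditions: i-BuOH, TsOH·H2O (cat.), toluene, reflux, Dean–Stark
Reagents that add atoms: 2-methylpropan-1-ol, CC(C)CO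
Why: Acid-catalysed vinylogous ester (enol ether) formation from a 1,3-dione, driven by azeotropic removal of water; no stereocentre is formed.

Step 2
Reactants: 2 3-isobutoxy-2-methylcyclohex-2-en-1-one
Product: 4 3-isobutoxy-2,6,6-trimethylcyclohex-2-en-1-one, via monomethyl enone 3 (not isolated)
Conditions: LiN(i-Pr)2 (1.1 equiv), THF, −78 °C, MeI; then LiN(i-Pr)2 (1.2 equiv), −78 °C, MeI, → 0 °C
Reagents that add atoms: iodomethane, CI
Why: Two cycles of kinetic α′-deprotonation and SN2 methylation (enolate alkylation of a vinylogous ester) build the gem-dimethyl carbon; the transient stereocentre of 3 vanishes in 4.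

Step 3
Reactants: 4 3-isobutoxy-2,6,6-trimethylcyclohex-2-en-1-one
Product: 6 2,4,4-trimethyl-3-vinylcyclohex-2-en-1-one, via bromomagnesium carbinolate 5 (not isolated)
Conditions: CH2=CHMgBr, CeCl3, THF, −78 → 0 °C; then 1 M HCl, 23 °C
Reagents that add atoms: vinylmagnesium bromide, C=C[Mg]Br; water, O
Why: Stork–Danheiser transposition: 1,2-addition of the vinyl nucleophile to the hindered ketone, then acid hydrolysis of the enol ether with loss of water and isobutanol gives the transposed dienone; no stereocentre is formed.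

Step 4
Reactants: 6 2,4,4-trimethyl-3-vinylcyclohex-2-en-1-one
Product: 7 (R)-2,4,4-trimethyl-3-vinylcyclohex-2-en-1-ol
Conditions: (S)-2-methyl-CBS-oxazaborolidine (20 mol%), catecholborane, toluene, −78 °C; aq. NaOH work-up
Reagents that add atoms: none
Why: Corey–Bakshi–Shibata reduction in which the α-methyl alkenyl arm is the large group, so the (S)-catalyst gives the (R)-carbinol (future C1); catecholborane at −78 °C leaves the vinyl group alone.

Step 5
Reactants: 7 (R)-2,4,4-trimethyl-3-vinylcyclohex-2-en-1-ol; 8 dimethyl but-2-ynedioate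
Product: 12 methyl 11-oxo-1β,11-epoxydrima-5,8-dien-12-oate, via trimethylsilyl ether 9 (not isolated), via silyloxy diester adduct 10 (not isolated), via hydroxy diester 11 (not isolated)
Conditions: (Me3Si)2NH, Me3SiCl (cat.), 60 °C, then evaporate; 8 (3 equiv), neat, 110 °C; then TsOH·H2O (cat.), MeOH, 50 °C
Reagents that add atoms: none
Why: Thermal Diels–Alder reaction in which the alkyne adds to the diene face anti to the pseudoaxial, non-hydrogen-bonding OSiMe3 group, which sets C10 with its methyl cis to the C1 oxygen; acid methanolysis then frees the 1β-hydroxyl, which lies peri to the C9 ester and closes the γ-lactone (the C12 ester cannot reach it).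

Step 6
Reactants: 12 methyl 11-oxo-1β,11-epoxydrima-5,8-dien-12-oate
Product: 16 methyl 5α-hydroxy-11-oxo-1β,11-epoxy-9αH-drim-7-en-12-oate, via hydroperoxide 13 (not isolated), via dienyl alcohol 14 (not isolated), via copper dienolate 15 (not isolated)
Conditions: O2, tetraphenylporphyrin (0.5 mol%), white LEDs, toluene, 0 °C; Ar purge, PPh3 (1.2 equiv), 0 °C; then Cu(OAc)2·H2O (5 mol%), 1,2-bis(diphenylphosphino)benzene (5 mol%), (EtO)2MeSiH (2 equiv), t-BuOH (2 equiv), 0 → 23 °C
Reagents that add atoms: dioxygen, O=O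
Why: Proposed new method: a one-flask ene/1,6-hydride transposition that amounts to Markovnikov hydration of C5=C6 with a shift of C8=C9 to C7=C8 — singlet oxygen can only attack the electron-rich trisubstituted C5=C6 bond of the skipped diene, must take its hydrogen from the doubly allylic C7 (the only allylic C–H) and approaches the α face away from the two β-axial methyl groups on C4 and C10, so the Schenck ene reaction forms the C5–O bond on the α face and leaves the C6=C7–C8=C9 dienyl lactone 13 (reduced by PPh3 to 14); a phosphine-ligated monovalent copper hydride then delivers hydride to C6, the only unhindered electrophilic carbon (δ to the lactone carbonyl, whereas C8 and C9 are fully substituted), and the copper dienolate 15 is protonated by t-BuOH at C9 from the α face because the 1β,11-lactone bridge can only span a β-oriented C9–C11 bond; the closest known reactions are the Schenck ene reaction of 1,4-cyclohexadienes and [(Ph3P)CuH]6-type conjugate (1,4- and 1,6-) reductions of enoates and enynoates, and to my knowledge neither the telescoped sequence nor a 1,6-reduction of a δ-hydroxy dienyl alkylidene lactone with lactone-directed α-protonation has been described.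

Step 7
Reactants: 16 methyl 5α-hydroxy-11-oxo-1β,11-epoxy-9αH-drim-7-en-12-oate
Product: 17 9αH-drim-7-ene-1β,5α,11,12-tetraol
Conditions: LiAlH4, THF, 0 → 23 °C; Fieser work-up
Reagents that add atoms: none
Why: Hydride reduction of the γ-lactone and 1,2-reduction of the conjugated methyl ester give the 1β-ol and the 11,12-diol; no stereocentre is touched.

Step 8
Reactants: 17 9αH-drim-7-ene-1β,5α,11,12-tetraol
Product: 18 11,12-bis(triethylsilyloxy)-9αH-drim-7-ene-1β,5α-diol
Conditions: Et3SiCl (2.2 equiv), imidazole, CH2Cl2, −40 → 0 °C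
Reagents that add atoms: chlorotriethylsilane, CC[Si](Cl)(CC)CC
Why: Rate-selective silylation: the two primary hydroxyls react far faster than the neopentyl-type secondary 1β-OH and the tertiary 5α-OH.

Step 9
Reactants: 19 (E)-4-hydroxycinnamic acid
Product: 21 (E)-4-(tert-butyldimethylsilyloxy)cinnamic acid, via silyl ester 20 (not isolated)
Conditions: t-BuMe2SiCl (2.3 equiv), imidazole, DMF, 23 °C; then AcOH, THF, H2O, 23 °C
Reagents that add atoms: tert-butyldimethylsilyl chloride, CC(C)(C)[Si](C)(C)Cl
Why: Exhaustive silylation followed by selective hydrolysis of the labile silyl ester, the aryl silyl ether being stable to dilute acid.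

Step 10
Reactants: 18 11,12-bis(triethylsilyloxy)-9αH-drim-7-ene-1β,5α-diol; 21 (E)-4-(tert-butyldimethylsilyloxy)cinnamic acid
Product: 23 5α-hydroxy-11,12-bis(triethylsilyloxy)-9αH-drim-7-en-1β-yl (E)-4-(tert-butyldimethylsilyloxy)cinnamate, via mixed anhydride 22 (not isolated)
Conditions: 21 (1.5 equiv), 2,4,6-Cl3C6H2COCl, Et3N, toluene, 23 °C; then 18, DMAP, toluene, 60 °C
Reagents that add atoms: none
Why: Yamaguchi esterification: the acylpyridinium ion from the mixed anhydride acylates the only reactive free hydroxyl (1β-OH; the tertiary 5α-OH is inert), forming the C1–O ester bond with retention at C1.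

Step 11
Reactants: 23 5α-hydroxy-11,12-bis(triethylsilyloxy)-9αH-drim-7-en-1β-yl (E)-4-(tert-butyldimethylsilyloxy)cinnamate
Product: 24 5α-hydroxy-11,12-dioxo-9αH-drim-7-en-1β-yl (E)-4-(tert-butyldimethylsilyloxy)cinnamate
Conditions: (COCl)2, DMSO, CH2Cl2, −78 → −40 °C; Et3N, −78 → 0 °C
Reagents that add atoms: none
Why: Swern oxidation applied directly to primary triethylsilyl ethers (the chlorosulfonium salt exchanges silyl for alkoxysulfonium), so C11 and C12 both become aldehydes before any hydroxy aldehyde can lactolise, and the brief cold exposure to Et3N preserves C9.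

Step 12
Reactants: 24 5α-hydroxy-11,12-dioxo-9αH-drim-7-en-1β-yl (E)-4-(tert-butyldimethylsilyloxy)cinnamate
Product: 25 5α-hydroxy-11,12-dioxo-9αH-drim-7-en-1β-yl (E)-4-hydroxycinnamate
Conditions: HF·pyridine, pyridine, THF, 0 °C
Reagents that add atoms: none
Why: Fluoride cleavage of the aryl silyl ether under buffered, non-basic conditions that spare the epimerisable 1,4-dialdehyde, the cinnamate and the tertiary alcohol.

## Compound list

1 | 2-methylcyclohexane-1,3-dione | CC1C(=O)CCCC1=O | starting material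
2 | 3-isobutoxy-2-methylcyclohex-2-en-1-one | CC1=C(OCC(C)C)CCCC1=O | intermediate
3 | 3-isobutoxy-2,6-dimethylcyclohex-2-en-1-one (racemic, not isolated) | CC1CCC(OCC(C)C)=C(C)C1=O | intermediate
4 | 3-isobutoxy-2,6,6-trimethylcyclohex-2-en-1-one | CC1(C)CCC(OCC(C)C)=C(C)C1=O | intermediate
5 | bromomagnesium 3-isobutoxy-2,6,6-trimethyl-1-vinylcyclohex-2-en-1-olate (racemic, not isolated) | CC1(C)CCC(OCC(C)C)=C(C)C1(O[Mg]Br)C=C | intermediate
6 | 2,4,4-trimethyl-3-vinylcyclohex-2-en-1-one | CC1(C)CCC(=O)C(C)=C1C=C | intermediate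
7 | (R)-2,4,4-trimethyl-3-vinylcyclohex-2-en-1-ol | CC1(C)CC[C@@H](O)C(C)=C1C=C | intermediate
8 | dimethyl but-2-ynedioate | COC(=O)C#CC(=O)OC | starting material
9 | (R)-trimethyl[(2,4,4-trimethyl-3-vinylcyclohex-2-en-1-yl)oxy]silane (not isolated) | CC1(C)CC[C@@H](O[Si](C)(C)C)C(C)=C1C=C | intermediate
10 | dimethyl 1β-(trimethylsilyloxy)drima-5,8-diene-11,12-dioate (10β-methyl, not isolated) | CC1(C)CC[C@@H](O[Si](C)(C)C)[C@]2(C)C(C(=O)OC)=C(C(=O)OC)CC=C12 | intermediate
11 | dimethyl 1β-hydroxydrima-5,8-diene-11,12-dioate (not isolated) | CC1(C)CC[C@@H](O)[C@]2(C)C(C(=O)OC)=C(C(=O)OC)CC=C12 | intermediate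
12 | methyl 11-oxo-1β,11-epoxydrima-5,8-dien-12-oate (11→1β γ-lactone, 10β-methyl) | CC1(C)CC[C@@H](O3)[C@]2(C)C(C3=O)=C(C(=O)OC)CC=C12 | intermediate
13 | methyl 5α-hydroperoxy-11-oxo-1β,11-epoxydrima-6,8-dien-12-oate (not isolated) | CC1(C)CC[C@@H](O3)[C@]2(C)C(C3=O)=C(C(=O)OC)C=C[C@@]12OO | intermediate
14 | methyl 5α-hydroxy-11-oxo-1β,11-epoxydrima-6,8-dien-12-oate (not isolated) | CC1(C)CC[C@@H](O3)[C@]2(C)C(C3=O)=C(C(=O)OC)C=C[C@@]12O | intermediate
15 | monovalent copper dienolate of 16 (O-bound at C11, C9=C11 and C7=C8, ligand omitted, not isolated) | CC1(C)CC[C@@H](O3)[C@]2(C)C(=C3O[Cu])C(C(=O)OC)=CC[C@@]12O | intermediate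
16 | methyl 5α-hydroxy-11-oxo-1β,11-epoxy-9αH-drim-7-en-12-oate | CC1(C)CC[C@@H](O3)[C@]2(C)[C@@H](C3=O)C(C(=O)OC)=CC[C@@]12O | intermediate
17 | 9αH-drim-7-ene-1β,5α,11,12-tetraol | CC1(C)CC[C@@H](O)[C@]2(C)[C@@H](CO)C(CO)=CC[C@@]12O | intermediate
18 | 11,12-bis(triethylsilyloxy)-9αH-drim-7-ene-1β,5α-diol | CC1(C)CC[C@@H](O)[C@]2(C)[C@@H](CO[Si](CC)(CC)CC)C(CO[Si](CC)(CC)CC)=CC[C@@]12O | intermediate
19 | (E)-4-hydroxycinnamic acid (p-coumaric acid) | OC(=O)/C=C/c1ccc(O)cc1 | starting material
20 | tert-butyldimethylsilyl (E)-4-(tert-butyldimethylsilyloxy)cinnamate (not isolated) | CC(C)(C)[Si](C)(C)OC(=O)/C=C/c1ccc(O[Si](C)(C)C(C)(C)C)cc1 | intermediate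
21 | (E)-4-(tert-butyldimethylsilyloxy)cinnamic acid | OC(=O)/C=C/c1ccc(O[Si](C)(C)C(C)(C)C)cc1 | intermediate
22 | (E)-4-(tert-butyldimethylsilyloxy)cinnamic 2,4,6-trichlorobenzoic anhydride (not isolated) | O=C(OC(=O)/C=C/c1ccc(O[Si](C)(C)C(C)(C)C)cc1)c1c(Cl)cc(Cl)cc1Cl | intermediate
23 | 5α-hydroxy-11,12-bis(triethylsilyloxy)-9αH-drim-7-en-1β-yl (E)-4-(tert-butyldimethylsilyloxy)cinnamate | CC1(C)CC[C@@H](OC(=O)/C=C/c2ccc(O[Si](C)(C)C(C)(C)C)cc2)[C@]2(C)[C@@H](CO[Si](CC)(CC)CC)C(CO[Si](CC)(CC)CC)=CC[C@@]12O | intermediate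
24 | 5α-hydroxy-11,12-dioxo-9αH-drim-7-en-1β-yl (E)-4-(tert-butyldimethylsilyloxy)cinnamate | CC1(C)CC[C@@H](OC(=O)/C=C/c2ccc(O[Si](C)(C)C(C)(C)C)cc2)[C@]2(C)[C@@H](C=O)C(C=O)=CC[C@@]12O | intermediate
25 | 5α-hydroxy-11,12-dioxo-9αH-drim-7-en-1β-yl (E)-4-hydroxycinnamate (CNP0323926.1) | CC1(C)CC[C@@H](OC(=O)/C=C/c2ccc(O)cc2)[C@]2(C)[C@@H](C=O)C(C=O)=CC[C@@]12O | target

## Step count and risks

Total step count: 12. Longest linear sequence: 11 steps (1 → 25 through steps 1–8 and 10–12; step 9 is the side branch).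

**Step 6 (proposed new step).** The copper hydride could add in the wrong sense or reduce sluggishly, or the ene reaction could be slow on the hindered alkene. The fallback uses known chemistry, sets out from 12 and returns at 16. Mukaiyama hydration of 12 (Co(acac)2, PhSiH3, O2, i-PrOH, 23 °C) hydrates only the electron-rich C5=C6 bond from the α face and gives methyl 5α-hydroxy-11-oxo-1β,11-epoxydrim-8-en-12-oate F1. Kinetic deconjugation with LiN(i-Pr)2 (2.5 equiv, THF, −78 °C) removes the γ-hydrogen at C7 to give the dilithium alkoxide dienolate F2. A cold acetic acid quench protonates C9 from the α face and delivers 16. This costs one extra step.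

**Step 10 (acylation of the hindered 1β-hydroxyl).** The peri CH2OSiEt3 group and the quaternary C10 may block the bulky cinnamoyl donor. The fallback sets out from 18 and returns at 23. The small, highly reactive acryloyl chloride (i-Pr2NEt, DMAP, CH2Cl2, 0 °C) forms the C1–O ester bond first, giving 5α-hydroxy-11,12-bis(triethylsilyloxy)-9αH-drim-7-en-1β-yl acrylate F3. A Mizoroki–Heck coupling with tert-butyl(4-iodophenoxy)dimethylsilane (Pd(OAc)2, P(o-tol)3, Et3N, MeCN, 70 °C) then builds the (E)-cinnamate and gives 23.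

**Step 11 (direct Swern oxidation of the bis(silyl ether)).** The neopentyl-type C11 silyl ether may exchange slowly, leaving a mono-aldehyde. The fallback sets out from 23 and returns at 24. Mild acid methanolysis (pyridinium tosylate, MeOH, CH2Cl2, 0 °C) removes only the two primary triethylsilyl groups and gives 5α,11,12-trihydroxy-9αH-drim-7-en-1β-yl (E)-4-(tert-butyldimethylsilyloxy)cinnamate F4. The free 11,12-diol is then oxidised by the classical Swern protocol used for drim-7-ene-11,12-diols, in which both hydroxyls are activated before base is added, to give 24.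

## Further compounds

F1 | step 6 | methyl 5α-hydroxy-11-oxo-1β,11-epoxydrim-8-en-12-oate | CC1(C)CC[C@@H](O3)[C@]2(C)C(C3=O)=C(C(=O)OC)CC[C@@]12O
F2 | step 6 | dilithium alkoxide dienolate of F1 (C11 enolate, C7=C8) | CC1(C)CC[C@@H](O3)[C@]2(C)C(=C3[O-])C(C(=O)OC)=CC[C@@]12[O-].[Li+].[Li+]
F3 | step 10 | 5α-hydroxy-11,12-bis(triethylsilyloxy)-9αH-drim-7-en-1β-yl acrylate | CC1(C)CC[C@@H](OC(=O)C=C)[C@]2(C)[C@@H](CO[Si](CC)(CC)CC)C(CO[Si](CC)(CC)CC)=CC[C@@]12O
F4 | step 11 | 5α,11,12-trihydroxy-9αH-drim-7-en-1β-yl (E)-4-(tert-butyldimethylsilyloxy)cinnamate | CC1(C)CC[C@@H](OC(=O)/C=C/c2ccc(O[Si](C)(C)C(C)(C)C)cc2)[C@]2(C)[C@@H](CO)C(CO)=CC[C@@]12O
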